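**Strategy.** The oxolan-2-one ring (O1, C2 carbonyl, C3 methylidene carbon, C4 carboxyl carbon, C5 chain carbon) is read as the Baeyer–Villiger product of a cyclobutanone made of C2, C3, C4 and C5. A chiral keteniminium salt from a 16-oxoheptadecanoyl amide (C5=C2) adds to (E)-cinnamyl acetate (C3=C4) in a [2+2] cycloaddition that forms C2–C3 and C4–C5 at once. The C2–C5 bond of the acyl chain closes the temporary four-membered ring and is later cut by oxygen insertion. Phenyl on C4 is a masked carboxyl and acetoxymethyl on C3 a masked methylidene, which also steers the oxygen insertion.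

Key step: step 3

Assumption: the (2R,5R)-auxiliary is taken to leave open the alkene face that leads to the (3R)-phenyl centre of 12 (smallest group of the incoming alkene carbon towards the syn-methyl group of the pyrrolidine); should the sense be opposite, the equally available (2S,5S)-amine takes its place and nothing else changes.

**Step 1**
Reactants: 1 12-bromododecanoic acid; 2 2-(3-chloropropyl)-2-methyl-1,3-dioxolane
Product: 5 16-oxoheptadecanoic acid, via Grignard reagent 3 (not isolated), via ketal acid 4 (not isolated)
Conditions: 2, Mg, THF, reflux; 1, MeMgCl, THF, −20 °C; combine, Li2CuCl4 (cat.), −20 °C → rt; then 2 M HCl, THF, rt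
Reagents that add atoms: water (O)
Why: Copper-catalysed cross-coupling of an alkyl Grignard reagent with a primary alkyl bromide (Kochi coupling) on the magnesium carboxylate joins the two chain pieces, and the acidic work-up hydrolyses the dioxolane to the methyl ketone; no stereocentre is involved.

**Step 2**
Reactants: 5 16-oxoheptadecanoic acid; 6 (2R,5R)-2,5-dimethylpyrrolidine
Product: 8 1-[(2R,5R)-2,5-dimethylpyrrolidin-1-yl]heptadecane-1,16-dione, via acid chloride 7 (not isolated)
Conditions: (COCl)2, DMF (cat.), CH2Cl2, 0 °C → rt; then 6, Et3N, CH2Cl2, 0 °C → rt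
Reagents that add atoms: none
Why: Acylation of the hindered secondary amine by the acid chloride (amide formation) should be clean, since the methyl ketone is inert to oxalyl chloride under these conditions and the auxiliary centres are not touched.

**Step 3**
Reactants: 8 1-[(2R,5R)-2,5-dimethylpyrrolidin-1-yl]heptadecane-1,16-dione; 9 (E)-cinnamyl acetate
Product: 12 (2R,3R,4R)-2-(acetoxymethyl)-4-(14-oxopentadecyl)-3-phenylcyclobutan-1-one, via keteniminium triflate 10 (not isolated), via cyclobutaniminium triflate 11 (not isolated)
Conditions: Tf2O, 2,6-di-tert-butyl-4-methylpyridine, 9 (3 equiv), ClCH2CH2Cl, −20 → 80 °C; then 1 M HCl, THF, 40 °C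
Reagents that add atoms: water (O)
Why: O-Triflation of the amide and loss of triflic acid give keteniminium salt 10, whose central carbon attacks the alkene carbon of 9 that carries the acetoxymethyl group, so that positive charge grows at the benzylic carbon, which is captured by the enamine carbon: a polar keteniminium–olefin [2+2] cycloaddition, the nitrogen analogue of the ketene–alkene cycloaddition. The cyclobutane ring is closed by this intermolecular [2+2] process (suprafacial on the alkene, the second bond forming by collapse of the enamine carbon onto the benzylic cation), and hydrolysis of iminium salt 11 gives the ketone. Regioselectivity rests on the styrene-type polarisation of 9, and chemoselectivity on the far higher nucleophilicity of the amide oxygen compared with the ketone and ester carbonyl groups towards Tf2O. The phenyl-bearing centre is set by the C2-symmetric pyrrolidine, which differentiates the faces of the alkene as it approaches the keteniminium carbon anti to the alkyl chain, and the E-geometry of 9 places acetoxymethyl and phenyl trans. The two centres next to the carbonyl group are epimerisable and should settle under the acidic hydrolysis in the all-trans arrangement, which fixes the chain trans to phenyl.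

**Step 4**
Reactants: 12 (2R,3R,4R)-2-(acetoxymethyl)-4-(14-oxopentadecyl)-3-phenylcyclobutan-1-one
Product: 13 [(3R,4R,5R)-2-oxo-5-(14-oxopentadecyl)-4-phenyloxolan-3-yl]methyl acetate
Conditions: mCPBA, CH2Cl2, 0 °C → rt
Reagents that add atoms: mCPBA (OOC(=O)c1cccc(Cl)c1)
Why: Baeyer–Villiger oxidation, in whose Criegee intermediate the ring carbon bearing the alkyl chain should migrate with retention because the other α-carbon is deactivated by its acetoxymethyl group, while the strained cyclobutanone reacts far faster than the methyl ketone of the chain.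

**Step 5**
Reactants: 13 [(3R,4R,5R)-2-oxo-5-(14-oxopentadecyl)-4-phenyloxolan-3-yl]methyl acetate
Product: 14 (2R,3S,4R)-4-(acetoxymethyl)-5-oxo-2-(14-oxopentadecyl)oxolane-3-carboxylic acid
Conditions: RuCl3·xH2O (cat.), NaIO4, CCl4/MeCN/H2O, rt
Reagents that add atoms: sodium periodate ([Na+].[O-][I](=O)(=O)=O); water (O)
Why: RuO4 formed in situ degrades the phenyl ring to a carboxylic acid whose carbon is the former ipso carbon (arene as masked carboxyl group), while lactone, acetate, ketone and the saturated chain are inert and the acidic medium leaves the stereocentres untouched.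

**Step 6**
Reactants: 14 (2R,3S,4R)-4-(acetoxymethyl)-5-oxo-2-(14-oxopentadecyl)oxolane-3-carboxylic acid
Product: 15 (2R,3S)-4-methylidene-5-oxo-2-(14-oxopentadecyl)oxolane-3-carboxylic acid
Conditions: DBU (3 equiv), CH2Cl2, 0 °C → rt; then 1 M HCl
Reagents that add atoms: none
Why: E1cB elimination of acetic acid from the β-acetoxy lactone sets up the exocyclic methylidene group, and because the reaction runs on the carboxylate the hydrogen α to it is not removed, so neither that centre nor the position of the double bond should change.

**Compound list**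
1 | 12-bromododecanoic acid | OC(=O)CCCCCCCCCCCBr | starting material
2 | 2-(3-chloropropyl)-2-methyl-1,3-dioxolane | CC1(CCCCl)OCCO1 | starting material
3 | [3-(2-methyl-1,3-dioxolan-2-yl)propyl]magnesium chloride | CC1(CCC[Mg]Cl)OCCO1 | intermediate
4 | 15-(2-methyl-1,3-dioxolan-2-yl)pentadecanoic acid | CC1(CCCCCCCCCCCCCCC(=O)O)OCCO1 | intermediate
5 | 16-oxoheptadecanoic acid | CC(=O)CCCCCCCCCCCCCCC(=O)O | intermediate
6 | (2R,5R)-2,5-dimethylpyrrolidine | C[C@@H]1CC[C@@H](C)N1 | starting material
7 | 16-oxoheptadecanoyl chloride | CC(=O)CCCCCCCCCCCCCCC(=O)Cl | intermediate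
8 | 1-[(2R,5R)-2,5-dimethylpyrrolidin-1-yl]heptadecane-1,16-dione | CC(=O)CCCCCCCCCCCCCCC(=O)N1[C@H](C)CC[C@H]1C | intermediate
9 | (E)-cinnamyl acetate, (2E)-3-phenylprop-2-en-1-yl acetate | CC(=O)OC/C=C/c1ccccc1 | starting material
10 | (2R,5R)-2,5-dimethyl-1-(16-oxoheptadec-1-en-1-ylidene)pyrrolidin-1-ium trifluoromethanesulfonate | CC(=O)CCCCCCCCCCCCCC=C=[N+]1[C@H](C)CC[C@H]1C.[O-]S(=O)(=O)C(F)(F)F | intermediate
11 | 1-[(2S,3R,4R)-2-(acetoxymethyl)-4-(14-oxopentadecyl)-3-phenylcyclobutylidene]-(2R,5R)-2,5-dimethylpyrrolidin-1-ium trifluoromethanesulfonate (drawn as the all-trans isomer) | CC(=O)OC[C@@H]1C(=[N+]2[C@H](C)CC[C@H]2C)[C@H](CCCCCCCCCCCCCC(C)=O)[C@H]1c3ccccc3.[O-]S(=O)(=O)C(F)(F)F | intermediate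
12 | (2R,3R,4R)-2-(acetoxymethyl)-4-(14-oxopentadecyl)-3-phenylcyclobutan-1-one (all-trans) | CC(=O)OC[C@@H]1C(=O)[C@H](CCCCCCCCCCCCCC(C)=O)[C@H]1c2ccccc2 | intermediate
13 | [(3R,4R,5R)-2-oxo-5-(14-oxopentadecyl)-4-phenyloxolan-3-yl]methyl acetate | CC(=O)OC[C@@H]1C(=O)O[C@H](CCCCCCCCCCCCCC(C)=O)[C@H]1c2ccccc2 | intermediate
14 | (2R,3S,4R)-4-(acetoxymethyl)-5-oxo-2-(14-oxopentadecyl)oxolane-3-carboxylic acid | CC(=O)OC[C@@H]1C(=O)O[C@H](CCCCCCCCCCCCCC(C)=O)[C@H]1C(=O)O | intermediate
15 | (2R,3S)-4-methylidene-5-oxo-2-(14-oxopentadecyl)oxolane-3-carboxylic acid | C=C1C(=O)O[C@H](CCCCCCCCCCCCCC(C)=O)[C@H]1C(=O)O | target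

**Total step count:** 6. **Longest linear sequence:** 6 steps (1 → 5 → 8 → 12 → 13 → 14 → 15).

**Steps most likely to fail**

(a) Step 3, the key step. The auxiliary sits far from the phenyl-bearing carbon and the ring may close stepwise, so facial discrimination may be poor and the acid series may not be enantiomerically pure. The fallback replaces auxiliary control by a classical resolution. It sets out from 14, before the amine-sensitive methylidene lactone exists. Acid 14 is crystallised from ethanol–ethyl acetate with 1-phenylethylamine as the 1-phenylethylammonium salt F1 (the amine is used as the enantiomer whose salt with the wanted acid is the less soluble one). The salt is split with cold dilute HCl, which returns to 14.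

(b) Step 4. In the Criegee intermediate the acetoxymethyl-bearing ring carbon may migrate in competition with the chain-bearing carbon, giving the regioisomeric lactone. The fallback exchanges the acetate for a much stronger acceptor before the oxidation. It sets out from 12: DBU in CH2Cl2 at 0 °C eliminates acetic acid to the methylidene ketone F2, which is not isolated. Sodium methanesulfinate and acetic acid in DMF add to it in a conjugate addition to give the sulfone ketone F3. Oxidation with mCPBA should now move only the chain-bearing carbon and give the sulfone lactone F4. RuCl3/NaIO4 converts the phenyl ring into the carboxyl group of the sulfone acid F5. DBU then expels methanesulfinate (E1cB), and the route is rejoined at 15.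

(c) Step 6. Under the amine base the freshly formed methylidene lactone may take up nucleophiles again or shift its double bond into the ring, a known weakness of this acid family. The fallback forms the double bond under neutral conditions by a sulfoxide syn-elimination. It sets out from 14: thiophenol and DBU in THF at 0 °C trap the methylidene lactone as soon as it forms, giving the sulfide F6. NaIO4 in aqueous methanol at 0 °C oxidises it to the sulfoxide F7. Heating in toluene at 110 °C expels benzenesulfenic acid and returns to 15.

**Further compounds**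
F1 | step 3 | 1-phenylethylammonium (2R,3S,4R)-4-(acetoxymethyl)-5-oxo-2-(14-oxopentadecyl)oxolane-3-carboxylate (cation drawn without its configuration) | CC(=O)OC[C@@H]1C(=O)O[C@H](CCCCCCCCCCCCCC(C)=O)[C@H]1C(=O)[O-].CC([NH3+])c1ccccc1
F2 | step 4 | (3S,4R)-2-methylidene-4-(14-oxopentadecyl)-3-phenylcyclobutan-1-one | C=C1C(=O)[C@H](CCCCCCCCCCCCCC(C)=O)[C@H]1c2ccccc2
F3 | step 4 | (2S,3R,4R)-2-[(methanesulfonyl)methyl]-4-(14-oxopentadecyl)-3-phenylcyclobutan-1-one | CS(=O)(=O)C[C@@H]1C(=O)[C@H](CCCCCCCCCCCCCC(C)=O)[C@H]1c2ccccc2
F4 | step 4 | (3S,4R,5R)-3-[(methanesulfonyl)methyl]-5-(14-oxopentadecyl)-4-phenyloxolan-2-one | CS(=O)(=O)C[C@@H]1C(=O)O[C@H](CCCCCCCCCCCCCC(C)=O)[C@H]1c2ccccc2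
F5 | step 4 | (2R,3S,4S)-4-[(methanesulfonyl)methyl]-5-oxo-2-(14-oxopentadecyl)oxolane-3-carboxylic acid | CS(=O)(=O)C[C@@H]1C(=O)O[C@H](CCCCCCCCCCCCCC(C)=O)[C@H]1C(=O)O
F6 | step 6 | (2R,3S,4S)-5-oxo-2-(14-oxopentadecyl)-4-[(phenylsulfanyl)methyl]oxolane-3-carboxylic acid | c2ccccc2SC[C@@H]1C(=O)O[C@H](CCCCCCCCCCCCCC(C)=O)[C@H]1C(=O)O
F7 | step 6 | (2R,3S,4S)-4-[(benzenesulfinyl)methyl]-5-oxo-2-(14-oxopentadecyl)oxolane-3-carboxylic acid (mixture at sulfur) | O=S(C[C@@H]1C(=O)O[C@H](CCCCCCCCCCCCCC(C)=O)[C@H]1C(=O)O)c2ccccc2
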